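## Structural features

The target is the (E)-4-hydroxycinnamic (p-coumaric) ester of a eudesmane alcohol. Two six-membered carbocycles, ring A (C1–C5, C10) and ring B (C5–C10), share the C5–C10 bond in a trans fusion, and the quaternary carbon C10 carries the angular methyl group C14. Ring A holds the only ring olefin, the trisubstituted C3=C4 bond with the C15 methyl group on C4. Ring B carries three contiguous stereocentres: C5 (allylic hydrogen on the α-face), C6 (axial ester oxygen on the β-face, syn to C14) and C7 (equatorial β-isopropyl group). C5 is also bonded to the fourth stereocentre, C10, and the absolute configuration is 5R,6R,7S,10R. The fragile parts are the cinnamate (base-labile ester, Michael acceptor, light-sensitive E olefin), the free phenol, and the C3=C4 olefin, which lies β,γ to C6, so that any C6 ketone met on the way can pull the double bond into conjugation and epimerise C5 and C7. The real difficulties are the enantioselective construction of quaternary C10, the axial C6–O bond wedged between C5, the isopropyl-bearing C7 and the syn-axial C14 methyl group (hard to set and hard to acylate), and the non-conjugated position of the ring A olefin. The key step exploits ring B: C6 is a carbonyl-level carbon flanked by C5 and by C7, which bears a C(CH3)2 unit, the pattern left when an acylium carbon C6, already attached to C5 of a finished ring A, adds to the inner carbon of a prenyl olefin C7=C11.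

## Logic of the disconnections

The phenolic O–H of 24 is exchanged for an O–Si bond, giving 23. A free phenol would compete in any acylation of the hindered C6 hydroxyl, so masking it lets the ester be made with a monofunctional acyl donor. The forward step must remove silicon without touching the cinnamate, which calls for buffered fluoride.

23 is cut at the acyl C–O bond on C6 into 18 and 21 (activated as 22). This is the only link between the terpene and the aromatic part, so the route becomes convergent and the stereochemical problem shrinks to a C15 alcohol. The forward step must acylate a very hindered axial alcohol, with retention at C6.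

18 is cut at the C6–H bond to 17. A C6 carbonyl allows hydride delivery from the α-face because the β-face is blocked by C14, which removes one stereocentre. The reagent must reduce faster than it enolises, since the olefin of 17 is β,γ to the carbonyl.

17 is cut at the C5–H bond with the olefin moved from C3=C4 to C4=C5, through 16 to 15. The conjugated isomer is what a ring closure delivers and tolerates, and it removes the C5 stereocentre and the labile arrangement from all earlier stages. The forward step must protonate the extended dienolate at C5, from the α-face, without loss at C7.

15 is cut at the C11–H and C12–H bonds to 14. An isopropenyl group is the natural terminus of a cationic closure onto a prenyl unit. The forward hydrogenation must take the 1,1-disubstituted olefin and leave the tetrasubstituted C4=C5 bond.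

14 is cut at the C6–C7 bond to 13. This opens ring B, removes C7 as a stereocentre and leaves a monocyclic compound whose only stereocentre is C10. The forward step needs chemoselective ionisation at C6, attack at C7 and not C11, clean discharge of the C11 cation, and chair control of C7.

13 is cut at C6–Cl to 12 and then at C5–C6, through 11, to 10. A one-carbon unit on a tetrasubstituted olefin carbon is best brought in by carbonylation of an enol sulfonate, and capture by acetate avoids hydrolysing a very hindered ester. The forward step needs palladium insertion into a hindered C–O bond and capture of the acyl species before it finds the side-chain olefin.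

10 is cut at the C7=C11 bond to 9, and 9 is taken back to the ester oxidation level in 8. The prenyl terminus has two identical methyl groups, so the olefination has no geometry issue, and the three-carbon ester chain is what a Michael addition provides. The forward steps need a partial reduction and an ylide that both leave the enol sulfonate alone.

8 is cut at the O–S bond, through 7, to 6. The C5 carbonyl of 6 has a single enolisable position (C4), so the enol sulfonate is regiodefined and also masks the ketone during the reduction. The forward step must enolise the ketone without touching the ester.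

6 is cut at the C9–C10 bond, through 5 and 4, to 1, 2 and 3. A quaternary carbon α to a ketone carrying a 2-(alkoxycarbonyl)ethyl chain is the retron of a Michael addition, and 2 supplies the absolute configuration. The forward step needs face-selective alkylation of the more substituted enamine tautomer.

21 is cut at its O–Si bond, through 20, to 19, which is commercial and already has the E olefin. The forward step must silylate the phenol and leave the acid free.

## Other disconnections considered

Alternative 1: The cut is the transannular C5–C10 bond, which opens both rings at once to the ten-membered (1(10)E,4E,6R,7S)-germacra-1(10),4-dien-6-ol A1. In the forward direction mild acid would protonate C1 of the C1=C10 olefin, C5 of the C4=C5 olefin would capture the tertiary C10 cation across the ring, and loss of H3 would give eudesm-3-en-6β-ol A2, which is identical with 18.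
- In its favour: it mirrors the biogenesis and forms both rings and both ring-fusion centres in one operation from a chair–chair conformer. It never passes through a C6 ketone, so C6 and C7 cannot epimerise and no deconjugation is needed. A2 is two steps from the target. On these points it is better than the chosen plan, which needs six steps after its ring closure.
- Against it here: A1 is a strained E,E-cyclodecadiene with two stereocentres, and its enantioselective synthesis would be longer and less certain than the whole chosen route (medium-ring closure, Cope rearrangement to the elemane skeleton on warming, conformers leading to different fusions). The C6 hydroxyl is allylic to C4=C5 and can ionise under the triggering acid. The C4 cation can lose H3, H15 or H5 or capture water, so the olefin position is not controlled.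
- Comparison: both plans close a ring by a cation–olefin reaction ended by proton loss. The chosen plan uses a six-membered chair with one existing stereocentre, whereas in A1 four stereochemical elements depend on the conformation of a ten-membered ring. In step count the alternative wins after the key step and should lose clearly before it.

Alternative 2: The cut is at C6–O and C5–Br of the bridged lactone A4, leading back to the achiral cis-cyclohexa-2,5-diene acid A3, which would come from Birch reduction–alkylation of an aromatic acid. Ring B is the former arene, C14 is the carboxyl carbon, and ring A would be closed later from the vinyl iodide carbon C4 onto C5. In the forward key step a cinchona-derived amine catalyst and N-bromosuccinimide would select one of the two enantiotopic olefins of A3; the carboxylate would attack C6 on the face of C14 and bromine would go to C5, fixing C10, C6 and C5 in A4.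
- In its favour: ring B with its quaternary carbon would come from a cheap arene in two steps. The asymmetric step is catalytic, which is better than the stoichiometric (recoverable) auxiliary of the chosen plan. The 6β-oxygen is tied to C14 by the lactone, which is better than relying on the hydride reduction of step 10. C7 is never α to a carbonyl, which is better than the chosen plan.
- Against it here: the cis relationship in A3 rests on a 1,4-induction in the Birch alkylation that is plausible but unsecured. C14 enters as a carboxyl and must be taken down to a methyl group at a neopentyl position. Ring A must be closed by joining C4 to the secondary, neopentyl-type C5 in place of bromine with the correct fusion, for instance by a radical or metal-mediated reductive coupling. The C8=C9 olefin must be hydrogenated without loss of C3=C4, and the (Z)-iodoalkene electrophile must be made.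
- Comparison: the key step is a catalyst-controlled desymmetrisation at least equal in quality to step 1, but the steps after it carry more risk than those after the acylium closure. The count is comparable up to the bicyclic core and several steps longer after it.

Alternative 3: The cut is the C9–C10 bond of the cross-conjugated dienone A6, leading back to the phenol A5. A5 is a 2,4-dimethylphenol whose C3 (the future C5) carries a four-carbon chain with the silyloxy group at C6, the isopropyl group at C7 and a primary bromide at C9. In the forward key step KOtBu would form the phenoxide, and its para carbon C10 would displace the bromide, closing ring B, dearomatising ring A and creating quaternary C10.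
- In its favour: C6 and C7 would be set in an open chain by well-understood aldol chemistry and are never epimerisable, which is better than the chosen plan at C7. No cationic step or acid-sensitive olefin is involved. After saturation of C1=C2, a reductive 1,3-transposition of the enone tosylhydrazone would deliver hydrogen to C5 and place the olefin at C3=C4, which is equal in directness to the deconjugation of step 9.
- Against it here: C10 would be formed under substrate control only, and the required isomer has the new methyl group syn-axial to the 6β-silyloxy group, so it arises from the more crowded transition state. The ortho carbon C4 is also nucleophilic and its attack would close an equally six-membered ring. The C3 carbonyl and the C1=C2 olefin are surplus and cost three or four steps, and A5 itself needs a multistep enantioselective synthesis.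
- Comparison: the ring closure is a substitution with a defined trajectory, a point in its favour for predictability of by-products. However, it creates the quaternary centre at the moment of least control, whereas the chosen plan sets C10 first by a reliable auxiliary method and lets the ring closure create only C7. In step count it would be the longest of the four.

Key step: step 7

Remark: positions are numbered as in eudesmane throughout, also for monocyclic intermediates (C11–C13 isopropyl, C14 on C10, C15 on C4). Commercial 1 is taken as the cis/trans mixture; the methyl-bearing α-carbon that does not become C10 stays a mixture of epimers in 4, 5 and 6 and becomes sp2 in 7, so no separation is planned.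

## Steps

Step 1
Reactants: 1 2,6-dimethylcyclohexanone; 2 (S)-1-phenylethylamine; 3 methyl acrylate
Product: 6 methyl 3-[(1R)-1,3-dimethyl-2-oxocyclohexyl]propanoate (C3 epimers), via ketimine 4 (not isolated), via adduct ketimine 5 (not isolated)
Conditions: 2 (1.05 equiv), TsOH (1 mol %), toluene, reflux, Dean–Stark; evaporate; 3 (1.3 equiv), THF, 60 °C; then 20% aq. AcOH, 25 °C
Reagents that add atoms: water, O
Why: Michael addition of a chiral ketimine through its more substituted secondary enamine tautomer (aza-ene-like transition state with internal N–H transfer); the acrylate approaches the enamine face anti to the phenyl group of the (S)-auxiliary, which should set the quaternary centre (future C10) as R in high enantiomeric excess, and mild acid hydrolysis returns the ketone and the auxiliary.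

Step 2
Reactants: 6 methyl 3-[(1R)-1,3-dimethyl-2-oxocyclohexyl]propanoate
Product: 8 methyl 3-[(1R)-1,3-dimethyl-2-(trifluoromethylsulfonyloxy)cyclohex-2-en-1-yl]propanoate, via potassium enolate 7 (not isolated)
Conditions: KN(SiMe3)2 (1.15 equiv), THF, −78 → −40 °C; PhNTf2 (1.2 equiv), −78 → 0 °C
Reagents that add atoms: N-phenylbis(trifluoromethanesulfonimide), O=S(=O)(N(c1ccccc1)S(=O)(=O)C(F)(F)F)C(F)(F)F
Why: Enol triflate formation by O-sulfonylation of a ketone enolate; only C4 carries an α-hydrogen and the ester α-protons are far less acidic, so the tetrasubstituted enolate is regiodefined, the epimeric methine is erased and C10 is untouched.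

Step 3
Reactants: 8 methyl 3-[(1R)-1,3-dimethyl-2-(trifluoromethylsulfonyloxy)cyclohex-2-en-1-yl]propanoate
Product: 9 3-[(1R)-1,3-dimethyl-2-(trifluoromethylsulfonyloxy)cyclohex-2-en-1-yl]propanal
Conditions: iBu2AlH (1.1 equiv), CH2Cl2, −78 °C; MeOH, then aq. KNaC4H4O6 (potassium sodium tartrate)
Reagents that add atoms: none
Why: Partial reduction of a methyl ester to the aldehyde with iBu2AlH at −78 °C, where over-reduction is suppressed; the tetrasubstituted enol triflate is inert to the hydride at this temperature.

Step 4
Reactants: 9 3-[(1R)-1,3-dimethyl-2-(trifluoromethylsulfonyloxy)cyclohex-2-en-1-yl]propanal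
Product: 10 (6R)-2,6-dimethyl-6-(4-methylpent-3-en-1-yl)cyclohex-1-en-1-yl trifluoromethanesulfonate
Conditions: iPrPPh3I (1.4 equiv), nBuLi (1.3 equiv), THF, 0 °C; 9, −78 → 25 °C
Reagents that add atoms: isopropyltriphenylphosphonium iodide, CC(C)[P+](c1ccccc1)(c1ccccc1)c1ccccc1.[I-]
Why: Wittig olefination of an unhindered aldehyde with the non-stabilised isopropylidene ylide; the two olefin substituents are identical, so there is no geometry to control, and the enol triflate does not react with the ylide.

Step 5
Reactants: 10 (6R)-2,6-dimethyl-6-(4-methylpent-3-en-1-yl)cyclohex-1-en-1-yl trifluoromethanesulfonate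
Product: 12 (6R)-2,6-dimethyl-6-(4-methylpent-3-en-1-yl)cyclohex-1-ene-1-carboxylic acid, via mixed acetic anhydride 11 (not isolated)
Conditions: Pd(OAc)2 (5 mol %), PPh3 (10 mol %), KOAc (4 equiv), CO (1 atm), DMF, 25 → 60 °C; then 1 M HCl
Reagents that add atoms: carbon monoxide, [C-]#[O+]; potassium acetate, CC(=O)[O-].[K+]
Why: Palladium-catalysed hydroxycarbonylation of an enol triflate: zerovalent palladium formed in situ from Pd(OAc)2 inserts into the C–OTf bond, CO insertion gives an acylpalladium species, acetate captures it as the mixed anhydride and aqueous work-up frees the acid, so the hydrolysis of a very hindered conjugated ester is avoided.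

Step 6
Reactants: 12 (6R)-2,6-dimethyl-6-(4-methylpent-3-en-1-yl)cyclohex-1-ene-1-carboxylic acid
Product: 13 (6R)-2,6-dimethyl-6-(4-methylpent-3-en-1-yl)cyclohex-1-ene-1-carbonyl chloride
Conditions: (COCl)2 (1.5 equiv), DMF (2 mol %), CH2Cl2, 0 → 25 °C; evaporate
Reagents that add atoms: oxalyl chloride, O=C(Cl)C(=O)Cl
Why: Standard acid chloride formation through the chloroiminium (Vilsmeier-type) catalyst; the acid has no α-hydrogen, so no ketene can form, and the volatile by-products are removed before the Lewis acid is added.

Step 7
Reactants: 13 (6R)-2,6-dimethyl-6-(4-methylpent-3-en-1-yl)cyclohex-1-ene-1-carbonyl chloride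
Product: 14 (7S,10R)-eudesma-4,11-dien-6-one (7β-isopropenyl; 10β-methyl)
Conditions: SnCl4 (1.1 equiv), 2,6-di-tert-butyl-4-methylpyridine (1.2 equiv), CH2Cl2, −78 °C; aq. NaHCO3 at −78 °C
Reagents that add atoms: none
Why: SnCl4 ionises the hindered acid chloride to an acylium ion at C6, which is conjugated with C4=C5 and has no α-hydrogen, and C6 attacks C7, the less substituted carbon of the trisubstituted olefin, so that the charge arrives at tertiary C11. The closest known reaction type is the Lewis acid-mediated intramolecular acylation of a trisubstituted olefin by an acid chloride (aliphatic Friedel–Crafts acylation or acylium-ene reaction), as in the closure of citronellic acid chloride to p-menthenones. Ring B closes through a six-membered chair-like transition state in the exo mode with respect to C7=C11; the seven-membered alternative through C11 would need a secondary cation. The C11 cation is discharged by loss of a C12 proton, most easily by a six-membered transfer to the carbonyl oxygen, which gives the non-conjugated isopropenyl group, and the hindered pyridine takes up that proton so that no free HCl remains to add to an olefin or to move the new double bond into conjugation. The one new stereocentre, C7, is controlled by the chair: the C7=C11 unit lies equatorially while the C14 methyl group is axial on C10, which gives the 7β (7S) isomer, and this is also the more stable epimer should C7 equilibrate. C10 takes no part and keeps its configuration. The selectivities needed are attack by the prenyl olefin only (C4=C5 is deactivated by the acylium group) and bond formation at C7 and not C11, and both follow from the substitution pattern of the side chain.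

Step 8
Reactants: 14 (7S,10R)-eudesma-4,11-dien-6-one
Product: 15 (7S,10R)-eudesm-4-en-6-one
Conditions: H2 (1 atm), RhCl(PPh3)3 (5 mol %), benzene–EtOH (1:1), 25 °C
Reagents that add atoms: none
Why: Homogeneous hydrogenation with RhCl(PPh3)3 reduces the unhindered 1,1-disubstituted olefin and leaves the tetrasubstituted C4=C5 enone alone; the neutral medium does not enolise C7.

Step 9
Reactants: 15 (7S,10R)-eudesm-4-en-6-one
Product: 17 (5R,7S,10R)-eudesm-3-en-6-one (5α-H; 7β-isopropyl), via potassium dienolate 16 (not isolated)
Conditions: KOtBu (5 equiv), tBuOH–THF, 25 °C, argon; inverse quench into 10% aq. AcOH, 0 °C; used crude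
Reagents that add atoms: none
Why: Deconjugation of an enone by kinetic protonation of its extended dienolate: excess KOtBu removes a γ-proton at C3 to give the thermodynamic dienolate C3=C4–C5=C6–O−, and the fast acetic acid quench protonates the α-carbon C5, leaving C3=C4; the proton arrives axially on the α-face of C5, opposite the angular C14 methyl group, which gives the trans fusion (5R), and the 7β-isopropyl group set in step 7 is the equatorial and favoured arrangement should C7 exchange.

Step 10
Reactants: 17 (5R,7S,10R)-eudesm-3-en-6-one
Product: 18 (5R,6R,7S,10R)-eudesm-3-en-6-ol (6β-OH)
Conditions: LiBH(sBu)3 (1.5 equiv), THF, −78 → −20 °C; NaOH, H2O2, 0 °C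
Reagents that add atoms: none
Why: Reduction of a hindered cyclohexanone with a bulky trialkylborohydride: the β-face of C6 is shielded by the syn-axial C14 methyl group, so hydride enters from the α-face (equatorial attack) and the axial 6β-alcohol (6R) results; at −78 °C reduction should outrun enolisation of the β,γ-unsaturated ketone.

Step 11
Reactants: 19 (E)-3-(4-hydroxyphenyl)prop-2-enoic acid (p-coumaric acid)
Product: 21 (E)-3-[4-(tert-butyldimethylsilyloxy)phenyl]prop-2-enoic acid, via bis-silyl compound 20 (not isolated)
Conditions: TBSCl (2.3 equiv), imidazole (5 equiv), DMF, 25 °C; then AcOH–THF–H2O (3:1:1), 25 °C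
Reagents that add atoms: tert-butyldimethylsilyl chloride, CC(C)(C)[Si](C)(C)Cl
Why: Silylation of phenol and acid followed by selective hydrolysis of the far more labile silyl ester leaves the phenol masked as its silyl ether; the E olefin is not affected.

Step 12
Reactants: 18 (5R,6R,7S,10R)-eudesm-3-en-6-ol; 21 (E)-3-[4-(tert-butyldimethylsilyloxy)phenyl]prop-2-enoic acid
Product: 23 (5R,6R,7S,10R)-eudesm-3-en-6-yl (E)-3-[4-(tert-butyldimethylsilyloxy)phenyl]prop-2-enoate, via acid chloride 22 (not isolated)
Conditions: 21 (2 equiv), (COCl)2, DMF (cat.), CH2Cl2, 0 → 25 °C, evaporate; 18, DMAP (1 equiv), Et3N (4 equiv), toluene, 60 °C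
Reagents that add atoms: none
Why: Acylation of a hindered axial secondary alcohol by an acid chloride under nucleophilic catalysis with DMAP (acylpyridinium intermediate); the silyl ether keeps the phenol from competing and the reaction at oxygen retains the C6 configuration.

Step 13
Reactants: 23 (5R,6R,7S,10R)-eudesm-3-en-6-yl (E)-3-[4-(tert-butyldimethylsilyloxy)phenyl]prop-2-enoate
Product: 24 (5R,6R,7S,10R)-eudesm-3-en-6-yl (E)-3-(4-hydroxyphenyl)prop-2-enoate (CNP0220414.1)
Conditions: Bu4NF (1.2 equiv), AcOH (1.2 equiv), THF, 0 °C
Reagents that add atoms: none
Why: Fluoride cleavage of an aryl silyl ether; buffering with acetic acid keeps the liberated phenoxide from attacking the cinnamate and leaves the hindered ester and the E olefin intact.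

## Compound list

1 | 2,6-dimethylcyclohexanone (cis/trans mixture) | CC1CCCC(C)C1=O | starting material
2 | (S)-1-phenylethylamine | C[C@H](N)c1ccccc1 | starting material
3 | methyl acrylate | C=CC(=O)OC | starting material
4 | (S)-N-(2,6-dimethylcyclohexylidene)-1-phenylethanamine | CC1CCCC(C)C1=N[C@@H](C)c1ccccc1 | intermediate
5 | methyl 3-[(1R)-1,3-dimethyl-2-{[(1S)-1-phenylethyl]imino}cyclohexyl]propanoate | COC(=O)CC[C@@]1(C)CCCC(C)C1=N[C@@H](C)c1ccccc1 | intermediate
6 | methyl 3-[(1R)-1,3-dimethyl-2-oxocyclohexyl]propanoate (C3 epimers) | COC(=O)CC[C@@]1(C)CCCC(C)C1=O | intermediate
7 | potassium (6R)-6-(3-methoxy-3-oxopropyl)-2,6-dimethylcyclohex-1-en-1-olate | COC(=O)CC[C@@]1(C)CCCC(C)=C1[O-].[K+] | intermediate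
8 | methyl 3-[(1R)-1,3-dimethyl-2-(trifluoromethylsulfonyloxy)cyclohex-2-en-1-yl]propanoate | COC(=O)CC[C@@]1(C)CCCC(C)=C1OS(=O)(=O)C(F)(F)F | intermediate
9 | 3-[(1R)-1,3-dimethyl-2-(trifluoromethylsulfonyloxy)cyclohex-2-en-1-yl]propanal | O=CCC[C@@]1(C)CCCC(C)=C1OS(=O)(=O)C(F)(F)F | intermediate
10 | (6R)-2,6-dimethyl-6-(4-methylpent-3-en-1-yl)cyclohex-1-en-1-yl trifluoromethanesulfonate | CC(C)=CCC[C@@]1(C)CCCC(C)=C1OS(=O)(=O)C(F)(F)F | intermediate
11 | acetic (6R)-2,6-dimethyl-6-(4-methylpent-3-en-1-yl)cyclohex-1-ene-1-carboxylic anhydride | CC1=C(C(=O)OC(C)=O)[C@@](C)(CCC=C(C)C)CCC1 | intermediate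
12 | (6R)-2,6-dimethyl-6-(4-methylpent-3-en-1-yl)cyclohex-1-ene-1-carboxylic acid | CC1=C(C(=O)O)[C@@](C)(CCC=C(C)C)CCC1 | intermediate
13 | (6R)-2,6-dimethyl-6-(4-methylpent-3-en-1-yl)cyclohex-1-ene-1-carbonyl chloride | CC1=C(C(=O)Cl)[C@@](C)(CCC=C(C)C)CCC1 | intermediate
14 | (7S,10R)-eudesma-4,11-dien-6-one | CC1=C2C(=O)[C@H](C(C)=C)CC[C@@]2(C)CCC1 | intermediate
15 | (7S,10R)-eudesm-4-en-6-one | CC1=C2C(=O)[C@H](C(C)C)CC[C@@]2(C)CCC1 | intermediate
16 | potassium (7S,10R)-eudesma-3,5-dien-6-olate | CC1=CCC[C@]2(C)CC[C@@H](C(C)C)C([O-])=C12.[K+] | intermediate
17 | (5R,7S,10R)-eudesm-3-en-6-one | CC1=CCC[C@]2(C)CC[C@@H](C(C)C)C(=O)[C@@H]12 | intermediate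
18 | (5R,6R,7S,10R)-eudesm-3-en-6-ol | CC1=CCC[C@]2(C)CC[C@@H](C(C)C)[C@@H](O)[C@@H]12 | intermediate
19 | (E)-3-(4-hydroxyphenyl)prop-2-enoic acid (p-coumaric acid) | O=C(O)/C=C/c1ccc(O)cc1 | starting material
20 | tert-butyldimethylsilyl (E)-3-[4-(tert-butyldimethylsilyloxy)phenyl]prop-2-enoate | CC(C)(C)[Si](C)(C)OC(=O)/C=C/c1ccc(O[Si](C)(C)C(C)(C)C)cc1 | intermediate
21 | (E)-3-[4-(tert-butyldimethylsilyloxy)phenyl]prop-2-enoic acid | O=C(O)/C=C/c1ccc(O[Si](C)(C)C(C)(C)C)cc1 | intermediate
22 | (E)-3-[4-(tert-butyldimethylsilyloxy)phenyl]prop-2-enoyl chloride | O=C(Cl)/C=C/c1ccc(O[Si](C)(C)C(C)(C)C)cc1 | intermediate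
23 | (5R,6R,7S,10R)-eudesm-3-en-6-yl (E)-3-[4-(tert-butyldimethylsilyloxy)phenyl]prop-2-enoate | CC1=CCC[C@]2(C)CC[C@@H](C(C)C)[C@@H](OC(=O)/C=C/c3ccc(O[Si](C)(C)C(C)(C)C)cc3)[C@@H]12 | intermediate
24 | (5R,6R,7S,10R)-eudesm-3-en-6-yl (E)-3-(4-hydroxyphenyl)prop-2-enoate (CNP0220414.1) | CC1=CCC[C@]2(C)CC[C@@H](C(C)C)[C@@H](OC(=O)/C=C/c3ccc(O)cc3)[C@@H]12 | target

## Step count and least certain steps

Total step count: 13. Longest linear sequence: 12 (steps 1 to 10, then 12 and 13); step 11 is the one-step side branch.

Step 7 (key step). The C11 cation may be discharged in more than one direction (proton loss toward C7 to the conjugated isopropylidene ketone, or chloride capture). Traces of protic acid may also pull the isopropenyl double bond into conjugation, after which the cross-conjugated dienone can undergo Lewis acid-induced electrocyclic closure, and the side-chain olefin may be hydrochlorinated before ring closure. The fallback keeps the C6–C7 disconnection but replaces the proton-losing terminus by an allylsilane, so that the cation ends by loss of silicon from C12 and no proton is released.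
- It sets out from 9: Wittig olefination with Ph3P=C(CH3)CH2SiMe3 (from EtPPh3Br, nBuLi, Me3SiCH2I, then nBuLi) should give the allylsilane enol triflate F1 as an E/Z mixture, which is immaterial.
- Hydroxycarbonylation as in step 5 should give the allylsilane acid F2.
- 1-Chloro-N,N,2-trimethylprop-1-en-1-amine (neutral, so that no HCl protodesilylates the allylsilane) should give the allylsilane acid chloride F3.
- SnCl4 in CH2Cl2 at −78 °C should then close ring B by the known Lewis acid-mediated acylation of an allylsilane. The route is rejoined at 14.

Step 9. Proton exchange at C7 while the dienolate is formed may erode the 7β configuration, because the preference for an equatorial isopropyl group beside an enolate oxygen is modest. Protonation at C3 in place of C5 would return 15, and 17 may reconjugate during quench and isolation. The fallback makes the dienolate regiospecifically under aprotic conditions and reduces the ketone without isolating it.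
- It sets out from 15: acid-catalysed enol acetylation (isopropenyl acetate, TsOH, reflux) should give the dienol acetate F4.
- MeLi (2 equiv) in THF at −78 °C should cleave it to the lithium dienolate F5 with no proton source present.
- Two equivalents of acetic acid at −78 °C should protonate C5 to give 17 in solution, and LiBH(sBu)3 added to the same flask should reduce it at once. The route is rejoined at 18.

Step 12. Acyl transfer to the axial hydroxyl, flanked by C5 and C7 and syn-axial to C14, may be so slow that the acylating agent is consumed by hydrolysis or by addition of the amine catalyst before the alcohol reacts. The fallback builds the cinnamate on the alcohol from a small acyl unit.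
- It sets out from 18: bromoacetyl bromide and pyridine in CH2Cl2 should give the bromoacetate F6.
- Triethyl phosphite at 120 °C (Arbuzov reaction) should give the phosphonoacetate F7.
- Horner–Wadsworth–Emmons olefination with commercial 4-(tert-butyldimethylsilyloxy)benzaldehyde (LiCl, DBU, MeCN) should give the E ester. The route is rejoined at 23.

Step 5. Oxidative addition and CO insertion at a tetrasubstituted enol triflate next to quaternary C10 may be slow, and capture of the hindered acylpalladium species by acetate may be inefficient. Hydrolysis of the triflate, or cyclisation of the organopalladium intermediate onto the prenyl olefin, could then compete. The fallback changes the nucleophile and the way the acid is released.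
- It sets out from 10: methoxycarbonylation (Pd(OAc)2, PPh3, Et3N, CO, MeOH–DMF, 60 °C), in which methanol in large excess traps the acyl species, should give the methyl ester F8.
- NaSEt in DMF at 100 °C should then cleave the ester by substitution at the methyl carbon, which avoids attack at the hindered carbonyl. The route is rejoined at 12.

Further compounds

F1 | step 7 | (6R)-2,6-dimethyl-6-[4-methyl-5-(trimethylsilyl)pent-3-en-1-yl]cyclohex-1-en-1-yl trifluoromethanesulfonate (E/Z mixture) | C[Si](C)(C)CC(C)=CCC[C@@]1(C)CCCC(C)=C1OS(=O)(=O)C(F)(F)F
F2 | step 7 | (6R)-2,6-dimethyl-6-[4-methyl-5-(trimethylsilyl)pent-3-en-1-yl]cyclohex-1-ene-1-carboxylic acid | CC1=C(C(=O)O)[C@@](C)(CCC=C(C)C[Si](C)(C)C)CCC1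
F3 | step 7 | (6R)-2,6-dimethyl-6-[4-methyl-5-(trimethylsilyl)pent-3-en-1-yl]cyclohex-1-ene-1-carbonyl chloride | CC1=C(C(=O)Cl)[C@@](C)(CCC=C(C)C[Si](C)(C)C)CCC1
F4 | step 9 | (7S,10R)-eudesma-3,5-dien-6-yl acetate | CC1=CCC[C@]2(C)CC[C@@H](C(C)C)C(OC(C)=O)=C12
F5 | step 9 | lithium (7S,10R)-eudesma-3,5-dien-6-olate | CC1=CCC[C@]2(C)CC[C@@H](C(C)C)C([O-])=C12.[Li+]
F6 | step 12 | (5R,6R,7S,10R)-eudesm-3-en-6-yl bromoacetate | CC1=CCC[C@]2(C)CC[C@@H](C(C)C)[C@@H](OC(=O)CBr)[C@@H]12
F7 | step 12 | (5R,6R,7S,10R)-eudesm-3-en-6-yl (diethoxyphosphoryl)acetate | CC1=CCC[C@]2(C)CC[C@@H](C(C)C)[C@@H](OC(=O)CP(=O)(OCC)OCC)[C@@H]12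
F8 | step 5 | methyl (6R)-2,6-dimethyl-6-(4-methylpent-3-en-1-yl)cyclohex-1-ene-1-carboxylate | CC1=C(C(=O)OC)[C@@](C)(CCC=C(C)C)CCC1
A1 | alternative 1 | (1(10)E,4E,6R,7S)-germacra-1(10),4-dien-6-ol | C/C1=C\CC/C(C)=C/[C@H](O)[C@H](C(C)C)CC1
A2 | alternative 1 | (5R,6R,7S,10R)-eudesm-3-en-6-ol (eudesm-3-en-6β-ol, identical with 18) | CC1=CCC[C@]2(C)CC[C@@H](C(C)C)[C@@H](O)[C@@H]12
A3 | alternative 2 | cis-1-[(3Z)-4-iodopent-3-en-1-yl]-4-isopropylcyclohexa-2,5-diene-1-carboxylic acid | OC(=O)[C@@]1(CC/C=C(/C)I)C=C[C@@H](C(C)C)C=C1
A4 | alternative 2 | 8-bromo-1-[(3Z)-4-iodopent-3-en-1-yl]-4-isopropyl-6-oxabicyclo[3.2.1]oct-2-en-7-one (bridged bromo γ-lactone) | O=C1O[C@@H]2[C@H](C(C)C)C=C[C@@]1(CC/C=C(/C)I)[C@H]2Br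
A5 | alternative 3 | 3-[4-bromo-1-(tert-butyldimethylsilyloxy)-2-isopropylbutyl]-2,4-dimethylphenol (C6 and C7 as in the target) | Cc1c(O)ccc(C)c1[C@H](O[Si](C)(C)C(C)(C)C)[C@H](C(C)C)CCBr
A6 | alternative 3 | 6β-(tert-butyldimethylsilyloxy)eudesma-1,4-dien-3-one | CC1=C2[C@H](O[Si](C)(C)C(C)(C)C)[C@H](C(C)C)CC[C@@]2(C)C=CC1=O
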